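Time is the easy setting to turn, so I start from the flasks and their readings.

| flask | substrate | remark | time |
|---|---|---|---|
| oak | 0.040 M | run made earlier |  |
| maple | 0.092 M | run made earlier |  |
| west | 0.030 M |  | 3.0 h |
| north-east | 0.050 M |  | 3.0 h |
| east | 0.080 M |  | 3.0 h |

- oak (time / min: ring / %, substrate / %): 6.00: 18, 81; 20.0: 35, 44; 40.0: 52, 26; 50.0: 58, 20; 80.0: 68, 9; 90.0: 73, 5; 120: 73, 7
- maple (time / min: ring / %, substrate / %): 20.0: 31, 40; 40.0: 46, 22; 50.0: 46, 14; 80.0: 59, 2; 90.0: 56, 3; 120: 58, 1

(readings scatter by 2 percentage points)

- a reading or a percentage of ring counts all its forms, free or not
- the concentration of ring that is asked is that of its free form alone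
- "hardly changes" means that all values lie within two and a half points (for a concentration: within two and a half percent of the largest)

- [ring] (only what is free in solution) at the end for west, north-east, east, in this order
- the course of these numbers from the first flask to the last (falls, then rises / rises all the way / falls all the way / hardly changes / rises, then falls)

In the oak run substrate falls from 26 % to 9 % between 40.0 min and 80.0 min, a half-life read as about 26.1 min. So 3.0 h is about 6.90 half-lives, and I treat the flasks as finished.

The charge is the next setting to turn. By 20.0 min the oak readings show 62.5 % of the lost substrate as ring, and by 20.0 min the maple readings show less, 51.7 %; this share is the selectivity. I take ring closure as first order and a side path as second order, so the selectivity at substrate concentration S is C/(C+S). At a mean substrate of 0.0644 M, maple gives 0.0688 M for the concentration at which both paths take substrate equally, the crossover concentration C. The same reading in oak gives 0.0480 M, but I keep maple's, where the paths run close to even.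

Far below C, ring equals the charge; far above it, ring grows with the logarithm of the charge. Summing the selectivity over the run joins both ends: ring = C ln(1 + charge/C). For west, north-east and east I get 0.0249 M, 0.0376 M and 0.0531 M. These count ring in all its forms, as the readings do.

The forecast gives 0.0236 M, 0.0349 M and 0.0482 M, which rises all the way. These are lower than my totals, and of the free form it says: “The runs show nothing about a bound form of ring”.

The flasks give 0.00370 M, 0.00373 M and 0.00375 M, so the course hardly changes.

    crystals ⇌ ring, rate k1*(cs1 - [ring]) while solid is left; crystals form when [ring] > cs1 (solubility = 3.60 mM, k = 0.00140 /s)
    2 substrate → open dimer (k = 0.00310 /M/s)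
    substrate + open dimer → open trimer (k = 0.00280 /M/s)
    substrate → decomposition product (k = 1.20 × 10⁻⁷ /s)
    substrate → ring (k = 4.00 × 10⁻⁴ /s)

The largest single effect on free ring in west is the low solubility of ring. The same run without it ends at 0.0241 M free, close to my 0.0249 M, so C still gives the ring made, while the flask itself keeps 68.1 % of its charge as crystals. East, the last flask, shows the same: without the low solubility it ends at 0.0496 M against my 0.0531 M, but the flask holds 0.00375 M free and 57.3 % of its charge as crystals.

The readings are calculated with made-up constants; scatter was added.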